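**Retrosynthetic overview**
- No ring is formed: the quinone ring is bought intact as 2-methyl-1,4-benzoquinone 1.
- Key disconnection (C–O): the C5–OMe bond. Forward, a new copper-catalysed aerobic methoxylation of 1 gives, through hydroquinone 2, 2-methoxy-5-methyl-1,4-benzoquinone 3.
- This C–O bond also fixes the later regiochemistry: the vinylogous ester in 3 leaves only the ring C–H next to the methyl group open to nucleophilic radicals.
- Second disconnection (C–C): the ring–C21 bond. Decarboxylative radical alkylation of 3 with docosanoic acid 4 gives target 5.

Assumptions: the target has no stereocentre and no stereogenic double bond, so no stereocontrol is needed; the route has only two steps, so both are ranked as the steps most likely to fail; short-lived radicals are treated as mechanistic species and carry no compound number.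

**Route**

Step 1
Reactants: 1 2-methyl-1,4-benzoquinone (toluquinone)
Product: 3 2-methoxy-5-methyl-1,4-benzoquinone, via 2-methoxy-5-methylbenzene-1,4-diol 2 (not isolated)
Conditions: Cu(OTf)2 (10 mol%), O2 (1 atm), MeOH (0.3 M), 45 °C, 16 h; cool to 0 °C, filter, recrystallise (MeOH)
Reagents that add atoms: methanol (CO)
Why: Proposed new method: aerobic copper-catalysed dehydrogenative oxa-Michael methoxylation, in which Cu(OTf)2 as Lewis acid activates 1 for conjugate addition of methanol at C5 (the site that Thiele–Winter acetoxylation and amine additions to 1 also choose, because the methyl group deactivates the C4 carbonyl so that the enolate forms at C1), tautomerisation gives hydroquinone 2, and divalent copper, recycled from monovalent copper by O2, dehydrogenates 2 (and any methylhydroquinone formed by redox exchange between 2 and 1) so that all material funnels to 3, a vinylogous ester that resists a second addition and crystallises out, with water as the only co-product and no nucleophilic counter-ion to compete; the closest known reaction types are the stoichiometric ZnCl2/MeOH methoxylation of quinones, which sacrifices half of the quinone as oxidant, and copper/O2 oxidation of hydroquinones to quinones.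

Step 2
Reactants: 3 2-methoxy-5-methyl-1,4-benzoquinone; 4 docosanoic acid (behenic acid)
Product: 5 3-henicosyl-5-methoxy-2-methyl-1,4-benzoquinone (= 6-henicosyl-2-methoxy-5-methyl-1,4-benzoquinone, the target)
Conditions: AgNO3 (0.3 equiv), (NH4)2S2O8 (1.5 equiv, added slowly), 4 (1.3 equiv), MeCN/H2O (2:1), 75 °C, 3 h
Reagents that add atoms: none
Why: Jacobsen–Torssell (Minisci-type) decarboxylative radical alkylation, in which divalent silver made from AgNO3 and persulfate oxidises 4 to the nucleophilic henicosyl radical with loss of CO2, the radical adds at C6 of 3 (the unsubstituted β-carbon of the C4 enone and the only ring C–H not made electron-rich by the methoxy group, the same site next to the methyl group that is alkylated in 2,3-dimethoxy-5-methyl-1,4-benzoquinone), and the adduct radical is oxidised back to the quinone.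

**Compound list**
1 | 2-methyl-1,4-benzoquinone (toluquinone) | CC1=CC(=O)C=CC1=O | starting material
2 | 2-methoxy-5-methylbenzene-1,4-diol | COc1cc(O)c(C)cc1O | intermediate (not isolated)
3 | 2-methoxy-5-methyl-1,4-benzoquinone | COC1=CC(=O)C(C)=CC1=O | intermediate
4 | docosanoic acid (behenic acid) | CCCCCCCCCCCCCCCCCCCCCC(=O)O | starting material
5 | 3-henicosyl-5-methoxy-2-methyl-1,4-benzoquinone (achiral) | CCCCCCCCCCCCCCCCCCCCCC1=C(C)C(=O)C=C(OC)C1=O | target

**Totals**
Total step count: 2. Longest linear sequence: 2 steps (1 → 3 → 5).

**Steps most likely to fail**

1. Step 1 (the proposed new method). The risks are slow aerobic turnover in the mildly acidic medium (stalling near half conversion, as in the stoichiometric reaction), some 6-methoxy regioisomer, and oxidative oligomerisation of 2. The fallback uses known chemistry only, sets out from 1 and comes back at 3. Thiele–Winter acetoxylation of 1 (Ac2O, cat. H2SO4, 40 °C) gives 2,4,5-triacetoxytoluene F1 with the oxygen already at the right carbon. Acid methanolysis (HCl, MeOH, reflux, under N2) gives 5-methylbenzene-1,2,4-triol F2. Aqueous FeCl3 oxidises this to 2-hydroxy-5-methyl-1,4-benzoquinone F3. Fischer-type O-methylation of this vinylogous acid (MeOH, cat. H2SO4, reflux) gives 3.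

2. Step 2. The risks are poor solubility of 4 in aqueous MeCN, modest conversion, over-oxidation of the product by persulfate, and minor attack at C3. The fallback gives up catalytic oxidative decarboxylation for a preformed radical source in a homogeneous, metal-free medium (Fieser alkylation); it sets out from 4 and comes back at 5. Acid 4 is converted with SOCl2 (neat, 70 °C) into docosanoyl chloride F4. This is treated with 30% H2O2 and aqueous NaOH (hexane/Et2O, 0 °C) to give didocosanoyl peroxide F5. Heating F5 (1.2 equiv) with 3 in AcOH at 95 °C gives 5; the peroxide serves as both alkyl source and oxidant.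

**Further compounds**
F1 | step 1 | 2,4,5-triacetoxytoluene (5-methylbenzene-1,2,4-triyl triacetate) | Cc1cc(OC(C)=O)c(OC(C)=O)cc1OC(C)=O
F2 | step 1 | 5-methylbenzene-1,2,4-triol | Cc1cc(O)c(O)cc1O
F3 | step 1 | 2-hydroxy-5-methyl-1,4-benzoquinone | CC1=CC(=O)C(O)=CC1=O
F4 | step 2 | docosanoyl chloride | CCCCCCCCCCCCCCCCCCCCCC(=O)Cl
F5 | step 2 | didocosanoyl peroxide | CCCCCCCCCCCCCCCCCCCCCC(=O)OOC(=O)CCCCCCCCCCCCCCCCCCCCC
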